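# Proposed total synthesis of CNP0200991.2 through an iminium Friedel–Crafts chromanol route

## Analysis of the target

The target is a 2,4,6-trihydroxybenzene-1,3-dicarbaldehyde whose fifth ring carbon carries the benzylic methine C1', which also bears an isobutyl group (C2', C3' and two methyls) and the quaternary carbon C3 of an octalin. In the octalin, ring A is C1–C2–C3–C4–C5–C6 with the trisubstituted double bond C1=C2 and a methyl on C3, and ring B is C1–C10–C9–C8–C7–C6 with a methyl on C10 and the carbinol carbon C11 (CMe2OH) on C7. There are five stereocentres, C1' (S), C3 (S), C6 (R), C7 (S) and C10 (R); on ring B the C10 methyl is cis to the C7 hydroxyisopropyl group and the C6–C5 bond is trans to both. With the C6 and C7 substituents equatorial the C10 methyl is axial, which in the saturated ketone intermediates is the less stable arrangement, so it has to be set kinetically and kept away from enolising conditions. C1' and C3 are contiguous, a tertiary benzylic carbon next to a quaternary one, which makes the aryl–C1' bond the most congested in the molecule and the hardest to form with stereocontrol. The triphenol is electron-rich and air-sensitive, and the tertiary alcohol and the C1=C2 alkene are acid-labile (ionisation, migration of the double bond towards C10), so late steps must avoid strong acid and phenol protecting groups that need harsh removal. The strategy rests on the fact that C1' is ortho to a phenol oxygen and β to C3', the branching carbon of the isobutyl chain: with C3' as a ketone carbonyl, C1' becomes the β-carbon of an (E)-enone attached to C3. The arene can then be unsubstituted phloroglucinol, whose three free positions are equivalent.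

## Retrosynthetic reasoning

**Formyl groups.** The two aryl–CHO bonds of 30 are cut first, giving triphenol 28. Aldehydes would not survive an ylide or a hydrogenation. In 28 the only two free ring positions are each flanked by two hydroxyls, so a double ortho-formylation has no regiochemical choice. It has to run under basic, non-ionising conditions because of the tertiary alcohol and the ring alkene.

**Isobutyl terminus.** 28 comes from the 1,1-disubstituted alkene 27 by addition of hydrogen. 27 comes from hemiketal 25 by replacing the masked carbonyl oxygen at C3' with a methylene carbon. This turns C3' into a carbonyl carbon and so uncovers the enone logic. Forward, the methylenation has to run on the ring-opened ketone, handled as its triphenoxide 26, and the hydrogenation has to spare the C1=C2 alkene.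

**Aryl–C1' bond and hemiketal (key disconnection).** 25 is cut at the hemiketal C–O bond, which leads to the open-chain ketone 24, and at the aryl–C1' bond, which leads to enone 22 and phloroglucinol 23. This is the only bond joining the two halves. Cutting C1'–C3 instead would mean forming a bond to a quaternary carbon. Forward, the step must add a carbon nucleophile to a hindered enone β-carbon with control of the C1' face, and the hemiketal closure pulls the reversible addition forward.

**Enone.** 22 is cut at C1'=C2' into aldehyde 20 and the stabilised ylide 21. 20 has no α-hydrogen, so it cannot epimerise or condense with itself, and a stabilised ylide gives the (E)-alkene.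

**Oxidation level and C11–O bond.** 20 goes back through diol 19 and silyl ether 18 to diene 16, by cutting the C11–O bond (Markovnikov hydration of the isopropenyl group). The hydroxyl is introduced only after the enolate, titanium and metathesis steps, so that no free alcohol is carried through them.

**Ring A.** 16 is cut at C1=C2 (ring-closing metathesis of triene 15), and the exocyclic methylene of 15 is traced to the C1 ketone of 14. A neutral metathesis places the alkene unambiguously between two allylic stereocentres (C6, C10) that would not tolerate acid or base. The ketone is what allows C6 and C10 to be set.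

**C5–C6 bond.** 14 is cut between C5 and C6 into ketone 12 and iodide 10. C6 is α to the carbonyl, so an enolate alkylation joins the chiral-pool ring B to the fragment that carries C3. The electrophile should enter anti to both the C7 and the C10 substituents.

**C10.** 12 comes from (S)-carvone 11 by adding hydrogen across the enone. Chemical conjugate reduction followed by axial protonation would give the trans isomer, so an enzymatic reduction that fixes C10 independently of C7 is used.

**C3 fragment.** 10 comes from cyclic ether 9 by regioselective ring opening, 9 from diol 7, and 7 from imide 6 by reduction. 6 is cut at C3–C4 into the dienolate 5 of imide 3 and bromoacetate 4. 3 comes from auxiliary 1 and acid chloride 2. The vinyl group on C3 arises by deconjugation of the tigloyl unit, so the quaternary centre, its methyl, its vinyl and both oxygenated arms come from one auxiliary-controlled alkylation.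

## Alternatives that were turned down

**Alternative 1: cationic enone–olefin cyclisation to close ring B.**
- Disconnection: the C6–C7 bond.
- Forward key step: Me2AlCl activates the ring A enone of substrate A2 (C2 carbonyl, C1=C6). The trisubstituted side-chain alkene C7=C11 attacks C6, and the C11 cation loses a proton, giving the keto-decalin A1 with a C7 isopropenyl group.
- For: ring B and the C6/C7 pair form in one step, and C10 comes from a chiral-pool side chain where it cannot epimerise. On this point the alternative is stronger than the chosen route, which needs an enzyme and a non-basic methylenation to protect C10. The chosen route offers instead the correct cis C7/C10 relationship by construction.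
- Against:
  - A chair transition state places the C10 methyl and the developing C7 substituent both equatorial. That is the 1,4-trans relationship, whereas the target needs cis.
  - The aryl–C1' bond and the C1'/C3 pair must already be present in A2, made without the help of the bicycle.
  - A1 is a C2 ketone with an isopropenyl group. Ketone-to-alkene conversion and hydration add about three steps.
  - The arene is carried as a trimethyl ether. Three aryl methyl ethers would have to be cleaved with a strong Lewis acid next to a tertiary alcohol and an acid-labile alkene.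
- Comparison: the chosen route keeps the arene unprotected and sets C1' with a catalyst.

**Alternative 2: phloroglucinol ring built last by [3+3] acylation.**
- Disconnection: the two ring bonds between the hydroxyl-bearing carbons next to C1' and the future formyl-bearing carbons.
- Forward key step: the substituted malonyl dichloride A4 doubly C-acylates the magnesium enolate of diester A5. The six-membered ring so formed enolises to the alkylphloroglucinol diester A3.
- For: no aromatic substitution at a hindered centre, and the two carbonyl carbons are placed by construction. This is stronger than the chosen route, which depends on a double formylation. The chosen route offers instead a commercial arene and no redox adjustment of esters.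
- Against:
  - A4 already contains the C1' stereocentre, so the difficult bond at the neopentyl carbon is only moved to an earlier malonate addition.
  - A hindered malonyl dichloride is prone to ketene formation, and C-acylation competes with O-acylation and pyranone formation.
  - Two esters must be brought to aldehydes in the presence of free phenols.
- Comparison: the route would be several steps longer and less convergent.

**Alternative 3: 6-endo radical conjugate cyclisation to close ring A.**
- Disconnection: the C5–C6 bond.
- Forward key step: the primary C5 radical from iodide A7 (Bu3SnH, azobisisobutyronitrile) adds to C6, the β-carbon of the ring B acylcyclohexene, giving keto-decalin A6.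
- For: neutral conditions, tolerance of steric bulk, and attack trans to the C7 substituent should set C6. It avoids the enolate alkylation of the chosen route and is as strong on C6. The chosen route offers instead a tin-free union and a direct entry to the C1=C2 alkene.
- Against:
  - A7 needs the C1'–C3 pair assembled in an acyclic α-quaternary ketone.
  - The primary radical must add to a trisubstituted enone carbon faster than it is reduced.
  - The product again needs two steps to turn the C2 ketone into the C1=C2 alkene.
  - The trimethoxyarene brings back the deprotection problem.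
- Comparison: the chosen route reaches the alkene directly by metathesis and needs no phenol protection.

Key step: step 14

**Assumptions.**
- The sodium dienolate of imide 3 is taken to react as the chelated enolate with the enolate oxygen syn to the α-methyl group and the electrophile entering opposite the benzyl group. With the (R)-auxiliary this gives the (S)-quaternary centre; if the sense is opposite, the (S)-auxiliary is used.
- 9-Amino-9-deoxy-epi-quinine is taken as the catalyst pseudo-enantiomer that delivers the (S)-configuration at C1'. Its quinidine-derived counterpart would be used otherwise.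

## Route

Step 1
Reactants: 1 (R)-4-benzyl-1,3-oxazolidin-2-one; 2 tigloyl chloride ((E)-2-methylbut-2-enoyl chloride)
Product: 3 (R)-4-benzyl-3-[(E)-2-methylbut-2-enoyl]-1,3-oxazolidin-2-one
Conditions: n-BuLi, THF, −78 °C; then 2, −78 → 0 °C
Reagents that add atoms: none
Why: N-acylation of the lithiated oxazolidinone with an acid chloride; the (E)-alkene is untouched.

Step 2
Reactants: 3; 4 tert-butyl bromoacetate
Product: 6 tert-butyl (3S)-3-{[(4R)-4-benzyl-2-oxo-1,3-oxazolidin-3-yl]carbonyl}-3-methylpent-4-enoate, via sodium dienolate 5 (not isolated)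
Conditions: NaN(SiMe3)2, THF, −78 °C; then 4, −78 → −40 °C
Reagents that add atoms: none
Why: Auxiliary-controlled deconjugative α-alkylation: γ-deprotonation gives the dienolate, which reacts at the α-carbon with the activated bromide to form the quaternary centre bearing methyl and vinyl; the benzyl group shields one face, so the electrophile should enter from the other and set C3 as S.

Step 3
Reactants: 6
Product: 7 (2S)-2-ethenyl-2-methylbutane-1,4-diol
Conditions: LiAlH4, THF, 0 → 40 °C
Reagents that add atoms: none
Why: Hydride reduction of the imide carbonyl and of the tert-butyl ester to the two primary alcohols with release of the auxiliary; the quaternary centre has no α-hydrogen and cannot epimerise.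

Step 4
Reactants: 7
Product: 9 (3S)-3-ethenyl-3-methyloxolane, via monotosylate 8 (not isolated)
Conditions: n-BuLi (1 equiv), THF, 0 °C; TsCl (1 equiv); n-BuLi (1 equiv), 0 → 60 °C
Reagents that add atoms: none
Why: Monosulfonylation of the less hindered alkoxide and 5-exo-tet Williamson closure by the neopentyl alkoxide, helped by the geminal substituents; the stereocentre is not involved.

Step 5
Reactants: 9
Product: 10 tert-butyl{[(2S)-2-ethenyl-4-iodo-2-methylbutyl]oxy}dimethylsilane
Conditions: TBSCl, NaI, MeCN, 25 → 55 °C
Reagents that add atoms: tert-butyldimethylsilyl chloride, CC(C)(C)[Si](C)(C)Cl; sodium iodide, [Na+].[I-]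
Why: Silyl iodide cleavage of a cyclic ether: the silyloxonium ion is opened by iodide in an SN2 step at the unhindered ring CH2, because the other α-carbon is neopentyl, so the iodide ends up on C5 and the silyl ether on the C1' oxygen.

Step 6
Reactants: 11 (S)-carvone ((5S)-2-methyl-5-(prop-1-en-2-yl)cyclohex-2-en-1-one)
Product: 12 (2R,5S)-2-methyl-5-(prop-1-en-2-yl)cyclohexan-1-one (cis-dihydrocarvone)
Conditions: ene-reductase (Old Yellow Enzyme 1), NADP+ (cat.), D-glucose, glucose dehydrogenase, phosphate buffer pH 7, 30 °C
Reagents that add atoms: none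
Why: Enzymatic asymmetric conjugate reduction of the enone: hydride from the flavin goes to C9 and a proton from the active site to C10 in a trans addition; the enzyme fixes C10 as R regardless of the 7S centre, which gives the cis isomer, and neutral pH prevents epimerisation to the more stable trans ketone.

Step 7
Reactants: 12; 10
Product: 14 (2R,3S,6R)-2-[(3S)-3-({[tert-butyl(dimethyl)silyl]oxy}methyl)-3-methylpent-4-en-1-yl]-6-methyl-3-(prop-1-en-2-yl)cyclohexan-1-one, via lithium enolate 13 (not isolated)
Conditions: LiN(iPr)2 (1.1 equiv), THF, −78 °C; then 10 (0.8 equiv), DMPU, −78 → −20 °C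
Reagents that add atoms: none
Why: Kinetic enolate alkylation: the amide base removes a proton from the CH2 group C6 and leaves the C10 methine alone; the iodide should enter C6 anti to the adjacent isopropenyl group and anti to the pseudoaxial C10 methyl, two effects that reinforce each other, so C6 is set as R, trans to both.

Step 8
Reactants: 14
Product: 15 tert-butyl{[(2S)-2-ethenyl-2-methyl-4-[(1R,3R,6S)-3-methyl-2-methylidene-6-(prop-1-en-2-yl)cyclohexyl]butyl]oxy}dimethylsilane
Conditions: Cp2Ti(μ-Cl)(μ-CH2)AlMe2, pyridine, THF–toluene, −40 → 0 °C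
Reagents that add atoms: Tebbe reagent Cp2Ti(μ-Cl)(μ-CH2)AlMe2 (chloride bridge to aluminium drawn as a Ti–Cl bond), C[Al](C)C[Ti](Cl)(C1C=CC=C1)C1C=CC=C1
Why: Tebbe methylenation: the non-basic titanium methylidene olefinates the hindered ketone without enolisation, so the epimerisable centres C6 and C10 keep their kinetic trans relationship.

Step 9
Reactants: 15
Product: 16 tert-butyl{[(2S,4aR,5S,8R)-2,8-dimethyl-5-(prop-1-en-2-yl)-2,3,4,4a,5,6,7,8-octahydronaphthalen-2-yl]methoxy}dimethylsilane
Conditions: second-generation Grubbs catalyst RuCl2(=CHPh)(H2IMes)(PCy3) (10 mol %), toluene, 80 °C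
Reagents that add atoms: none
Why: Ring-closing metathesis: the ruthenium carbene loads on the vinyl group and closes the six-membered ring onto the exocyclic methylene with loss of ethylene, giving the C1=C2 alkene; the isopropenyl group could only close a seven-membered ring and stays a spectator.

Step 10
Reactants: 16
Product: 18 2-[(1S,4R,6S,8aR)-6-({[tert-butyl(dimethyl)silyl]oxy}methyl)-4,6-dimethyl-1,2,3,4,6,7,8,8a-octahydronaphthalen-1-yl]propan-2-ol, via organomercurial 17 (not isolated)
Conditions: Hg(OAc)2, THF–H2O, 20 °C; then NaBH4, aq. NaOH, 0 °C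
Reagents that add atoms: water, O
Why: Markovnikov oxymercuration–demercuration: the terminal 1,1-disubstituted alkene reacts far faster than the trisubstituted ring alkene flanked by the quaternary C3, and no stereocentre is created.

Step 11
Reactants: 18
Product: 19 2-[(1S,4R,6S,8aR)-6-(hydroxymethyl)-4,6-dimethyl-1,2,3,4,6,7,8,8a-octahydronaphthalen-1-yl]propan-2-ol
Conditions: Bu4NF, THF, 20 °C
Reagents that add atoms: none
Why: Fluoride cleavage of the primary silyl ether; alcohol and alkene are inert.

Step 12
Reactants: 19
Product: 20 (2S,4aR,5S,8R)-5-(2-hydroxypropan-2-yl)-2,8-dimethyl-2,3,4,4a,5,6,7,8-octahydronaphthalene-2-carbaldehyde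
Conditions: Dess–Martin periodinane, NaHCO3, CH2Cl2, 0 → 20 °C
Reagents that add atoms: none
Why: Dess–Martin oxidation of the primary neopentyl alcohol; the tertiary alcohol cannot be oxidised and the aldehyde has no α-hydrogen, so neither epimerisation nor alkene migration is possible.

Step 13
Reactants: 20; 21 1-(triphenylphosphoranylidene)propan-2-one
Product: 22 (3E)-4-[(2R,4aR,5S,8R)-5-(2-hydroxypropan-2-yl)-2,8-dimethyl-2,3,4,4a,5,6,7,8-octahydronaphthalen-2-yl]but-3-en-2-one
Conditions: toluene, 100 °C
Reagents that add atoms: none
Why: Wittig reaction of a stabilised ylide with a non-enolisable aldehyde, giving the (E)-enone under thermodynamic control of the oxaphosphetane; the descriptor at the quaternary carbon changes only because the ligand priorities change.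

Step 14
Reactants: 22; 23 phloroglucinol (benzene-1,3,5-triol)
Product: 25 (4S)-4-[(2S,4aR,5S,8R)-5-(2-hydroxypropan-2-yl)-2,8-dimethyl-2,3,4,4a,5,6,7,8-octahydronaphthalen-2-yl]-2-methyl-3,4-dihydro-2H-chromene-2,5,7-triol (both epimers at the hemiketal carbon), via open-chain ketone 24 (not isolated)
Conditions: 23 (3 equiv), 9-amino-9-deoxy-epi-quinine (20 mol %), CF3CO2H (40 mol %), THF, 40 °C
Reagents that add atoms: none
Why: The primary amine condenses with the methyl ketone of 22 to an iminium ion in which the protonated quinuclidine and its counter-anion cover one face of C1'; phloroglucinol 23 attacks C1' through carbon in a Friedel–Crafts conjugate addition, rearomatises, and hydrolysis of the enamine releases ketone 24 and the catalyst. The closest known reaction type is the primary-amine (iminium) catalysed Friedel–Crafts conjugate addition–hemiketalisation of naphthols and of 4-hydroxycoumarin with enones. The ortho hydroxyl then adds to the ketone carbonyl in a 6-exo-trig closure to the 2-methylchroman-2-ol 25, which takes the ketone out of the retro-addition equilibrium. C1' is set by the catalyst through face selection on the iminium ion, chosen as the matched partner of the adjacent quaternary C3; the hemiketal carbon forms as a mixture and is erased in step 15. The step needs carbon- over oxygen-alkylation (the oxa-Michael adduct reverts, the carbon adduct is trapped), 1,4- over 1,2-addition (secured by iminium activation) and mono-alkylation (secured by the excess of 23 and the bulk of the first substituent). Regiochemistry is not an issue because the three free positions of 23 are equivalent, and the tertiary alcohol and ring alkene are inert to the buffered amine salt.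

Step 15
Reactants: 25
Product: 27 2-[(1S)-1-[(2S,4aR,5S,8R)-5-(2-hydroxypropan-2-yl)-2,8-dimethyl-2,3,4,4a,5,6,7,8-octahydronaphthalen-2-yl]-3-methylbut-3-en-1-yl]benzene-1,3,5-triol, via ring-opened tripotassium triphenoxide 26 (not isolated)
Conditions: KOtBu (3.2 equiv), THF, 0 °C; then Ph3P=CH2 (from Ph3PCH3Br, 5 equiv, and KOtBu, 4.8 equiv, THF), 0 → 60 °C; aq. NH4Cl work-up
Reagents that add atoms: methyltriphenylphosphonium bromide, C[P+](c1ccccc1)(c1ccccc1)c1ccccc1.[Br-]
Why: Wittig methylenation of a hemiketal through its ring-opened form: KOtBu deprotonates the two phenols and the hemiketal hydroxyl, which opens the ring to the triphenoxide 26 of the methyl ketone, and the preformed ylide then olefinates that ketone; C1' is β to the carbonyl and is not touched, and the mild work-up avoids acid cyclisation of a phenol onto the new alkene.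

Step 16
Reactants: 27
Product: 28 2-[(1S)-1-[(2S,4aR,5S,8R)-5-(2-hydroxypropan-2-yl)-2,8-dimethyl-2,3,4,4a,5,6,7,8-octahydronaphthalen-2-yl]-3-methylbutyl]benzene-1,3,5-triol
Conditions: H2 (1 atm), RhCl(PPh3)3 (10 mol %), benzene–EtOH, 20 °C
Reagents that add atoms: none
Why: Homogeneous hydrogenation that reduces the unhindered 1,1-disubstituted alkene and leaves the trisubstituted C1=C2 alkene next to the quaternary C3; no new stereocentre arises because C3' carries two methyl groups.

Step 17
Reactants: 28
Product: 30 5-[(1S)-1-[(2S,4aR,5S,8R)-5-(2-hydroxypropan-2-yl)-2,8-dimethyl-2,3,4,4a,5,6,7,8-octahydronaphthalen-2-yl]-3-methylbutyl]-2,4,6-trihydroxybenzene-1,3-dicarbaldehyde (CNP0200991.2), via monoaldehyde 29 (not isolated)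
Conditions: MgCl2 (6 equiv), Et3N (8 equiv), paraformaldehyde (12 equiv), THF, 66 °C; cold dilute HCl work-up
Reagents that add atoms: paraformaldehyde (formaldehyde), C=O
Why: Magnesium-mediated ortho-formylation of phenols: the magnesium phenoxide binds formaldehyde and delivers it to the ortho carbon, and the hydroxymethyl intermediate is oxidised by hydride transfer to a second formaldehyde; both free ring positions lie between two phenoxides, so both should react, and the basic medium spares the tertiary alcohol and the alkene.

## Compound list

1 | (R)-4-benzyl-1,3-oxazolidin-2-one | O=C1OC[C@@H](Cc2ccccc2)N1 | starting material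
2 | tigloyl chloride, (E)-2-methylbut-2-enoyl chloride | C/C=C(\C)C(=O)Cl | starting material
3 | (R)-4-benzyl-3-[(E)-2-methylbut-2-enoyl]-1,3-oxazolidin-2-one | C/C=C(\C)C(=O)N1C(=O)OC[C@H]1Cc1ccccc1 | intermediate
4 | tert-butyl bromoacetate | CC(C)(C)OC(=O)CBr | starting material
5 | sodium dienolate of 3 | [Na+].C=C/C(C)=C(/[O-])N1C(=O)OC[C@H]1Cc1ccccc1 | intermediate
6 | tert-butyl (3S)-3-{[(4R)-4-benzyl-2-oxo-1,3-oxazolidin-3-yl]carbonyl}-3-methylpent-4-enoate | CC(C)(C)OC(=O)C[C@@](C)(C=C)C(=O)N1C(=O)OC[C@H]1Cc1ccccc1 | intermediate
7 | (2S)-2-ethenyl-2-methylbutane-1,4-diol | OC[C@](CCO)(C)C=C | intermediate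
8 | (3S)-3-(hydroxymethyl)-3-methylpent-4-en-1-yl 4-methylbenzenesulfonate | Cc1ccc(cc1)S(=O)(=O)OCC[C@@](C)(C=C)CO | intermediate
9 | (3S)-3-ethenyl-3-methyloxolane | C=C[C@]1(C)CCOC1 | intermediate
10 | tert-butyl{[(2S)-2-ethenyl-4-iodo-2-methylbutyl]oxy}dimethylsilane | CC(C)(C)[Si](C)(C)OC[C@](CCI)(C)C=C | intermediate
11 | (S)-carvone | O=C1C(C)=CC[C@H](C(C)=C)C1 | starting material
12 | (2R,5S)-2-methyl-5-(prop-1-en-2-yl)cyclohexan-1-one (cis-dihydrocarvone) | O=C1[C@H](C)CC[C@H](C(C)=C)C1 | intermediate
13 | lithium enolate of 12 (C1=C6) | [Li+].[O-]C1=C[C@@H](C(C)=C)CC[C@H]1C | intermediate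
14 | (2R,3S,6R)-2-[(3S)-3-({[tert-butyl(dimethyl)silyl]oxy}methyl)-3-methylpent-4-en-1-yl]-6-methyl-3-(prop-1-en-2-yl)cyclohexan-1-one | O=C1[C@H](C)CC[C@H](C(C)=C)[C@H]1CC[C@@](C)(C=C)CO[Si](C)(C)C(C)(C)C | intermediate
15 | tert-butyl{[(2S)-2-ethenyl-2-methyl-4-[(1R,3R,6S)-3-methyl-2-methylidene-6-(prop-1-en-2-yl)cyclohexyl]butyl]oxy}dimethylsilane | C=C1[C@H](C)CC[C@H](C(C)=C)[C@H]1CC[C@@](C)(C=C)CO[Si](C)(C)C(C)(C)C | intermediate
16 | tert-butyl{[(2S,4aR,5S,8R)-2,8-dimethyl-5-(prop-1-en-2-yl)-2,3,4,4a,5,6,7,8-octahydronaphthalen-2-yl]methoxy}dimethylsilane | CC(C)(C)[Si](C)(C)OC[C@]1(C)C=C2[C@H](C)CC[C@H](C(C)=C)[C@H]2CC1 | intermediate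
17 | acetoxymercurio adduct of 16 (HgOAc on the former isopropenyl CH2, hydroxyl on C11, C11 epimers) | CC(C)(C)[Si](C)(C)OC[C@]1(C)C=C2[C@H](C)CC[C@H](C(C)(O)C[Hg]OC(C)=O)[C@H]2CC1 | intermediate
18 | 2-[(1S,4R,6S,8aR)-6-({[tert-butyl(dimethyl)silyl]oxy}methyl)-4,6-dimethyl-1,2,3,4,6,7,8,8a-octahydronaphthalen-1-yl]propan-2-ol | CC(C)(C)[Si](C)(C)OC[C@]1(C)C=C2[C@H](C)CC[C@H](C(C)(C)O)[C@H]2CC1 | intermediate
19 | 2-[(1S,4R,6S,8aR)-6-(hydroxymethyl)-4,6-dimethyl-1,2,3,4,6,7,8,8a-octahydronaphthalen-1-yl]propan-2-ol | OC[C@]1(C)C=C2[C@H](C)CC[C@H](C(C)(C)O)[C@H]2CC1 | intermediate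
20 | (2S,4aR,5S,8R)-5-(2-hydroxypropan-2-yl)-2,8-dimethyl-2,3,4,4a,5,6,7,8-octahydronaphthalene-2-carbaldehyde | O=C[C@]1(C)C=C2[C@H](C)CC[C@H](C(C)(C)O)[C@H]2CC1 | intermediate
21 | 1-(triphenylphosphoranylidene)propan-2-one | CC(=O)C=P(c1ccccc1)(c1ccccc1)c1ccccc1 | starting material
22 | (3E)-4-[(2R,4aR,5S,8R)-5-(2-hydroxypropan-2-yl)-2,8-dimethyl-2,3,4,4a,5,6,7,8-octahydronaphthalen-2-yl]but-3-en-2-one | CC(=O)/C=C/[C@]1(C)C=C2[C@H](C)CC[C@H](C(C)(C)O)[C@H]2CC1 | intermediate
23 | phloroglucinol | Oc1cc(O)cc(O)c1 | starting material
24 | (4S)-4-[(2S,4aR,5S,8R)-5-(2-hydroxypropan-2-yl)-2,8-dimethyl-2,3,4,4a,5,6,7,8-octahydronaphthalen-2-yl]-4-(2,4,6-trihydroxyphenyl)butan-2-one | CC(=O)C[C@H](c1c(O)cc(O)cc1O)[C@]1(C)C=C2[C@H](C)CC[C@H](C(C)(C)O)[C@H]2CC1 | intermediate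
25 | (4S)-4-[(2S,4aR,5S,8R)-5-(2-hydroxypropan-2-yl)-2,8-dimethyl-2,3,4,4a,5,6,7,8-octahydronaphthalen-2-yl]-2-methyl-3,4-dihydro-2H-chromene-2,5,7-triol (hemiketal epimers) | Oc1cc(O)c2c(c1)OC(C)(O)C[C@H]2[C@]1(C)C=C3[C@H](C)CC[C@H](C(C)(C)O)[C@H]3CC1 | intermediate
26 | tripotassium 2-[(1S)-1-[(2S,4aR,5S,8R)-5-(2-hydroxypropan-2-yl)-2,8-dimethyl-2,3,4,4a,5,6,7,8-octahydronaphthalen-2-yl]-3-oxobutyl]benzene-1,3,5-triolate | [K+].[K+].[K+].CC(=O)C[C@H](c1c([O-])cc([O-])cc1[O-])[C@]1(C)C=C2[C@H](C)CC[C@H](C(C)(C)O)[C@H]2CC1 | intermediate
27 | 2-[(1S)-1-[(2S,4aR,5S,8R)-5-(2-hydroxypropan-2-yl)-2,8-dimethyl-2,3,4,4a,5,6,7,8-octahydronaphthalen-2-yl]-3-methylbut-3-en-1-yl]benzene-1,3,5-triol | C=C(C)C[C@H](c1c(O)cc(O)cc1O)[C@]1(C)C=C2[C@H](C)CC[C@H](C(C)(C)O)[C@H]2CC1 | intermediate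
28 | 2-[(1S)-1-[(2S,4aR,5S,8R)-5-(2-hydroxypropan-2-yl)-2,8-dimethyl-2,3,4,4a,5,6,7,8-octahydronaphthalen-2-yl]-3-methylbutyl]benzene-1,3,5-triol | CC(C)C[C@H](c1c(O)cc(O)cc1O)[C@]1(C)C=C2[C@H](C)CC[C@H](C(C)(C)O)[C@H]2CC1 | intermediate
29 | 3-[(1S)-1-[(2S,4aR,5S,8R)-5-(2-hydroxypropan-2-yl)-2,8-dimethyl-2,3,4,4a,5,6,7,8-octahydronaphthalen-2-yl]-3-methylbutyl]-2,4,6-trihydroxybenzaldehyde | CC(C)C[C@H](c1c(O)cc(O)c(C=O)c1O)[C@]1(C)C=C2[C@H](C)CC[C@H](C(C)(C)O)[C@H]2CC1 | intermediate
30 | 5-[(1S)-1-[(2S,4aR,5S,8R)-5-(2-hydroxypropan-2-yl)-2,8-dimethyl-2,3,4,4a,5,6,7,8-octahydronaphthalen-2-yl]-3-methylbutyl]-2,4,6-trihydroxybenzene-1,3-dicarbaldehyde (CNP0200991.2) | CC(C)C[C@H](c1c(O)c(C=O)c(O)c(C=O)c1O)[C@]1(C)C=C2[C@H](C)CC[C@H](C(C)(C)O)[C@H]2CC1 | target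

## Step count and least certain steps

Total step count: 17. Longest linear sequence: 16 steps (steps 1–5, then 7–17); the ring B branch (step 6) joins at step 7.

**Step 14 (key step).** The conjugate addition may be slow or may stall, because C1' is bound to the quaternary C3 and the iminium β-carbon is neopentyl-like. Retro-addition before hemiketal closure, loss of catalyst by condensation of the amine with phloroglucinol, and poor facial selectivity in a mismatched pairing are the other likely failures. The fallback sets out from aldehyde 20 and comes back to the route at alkene 27. 1,3,5-Tris(methoxymethoxy)benzene is lithiated with n-BuLi to 2,4,6-tris(methoxymethoxy)phenyllithium F1, which adds to the formyl group of 20 to give the benzylic alcohol F2. Ionisation of F2 with catalytic Sc(OTf)3 in the presence of trimethyl(2-methylallyl)silane (Hosomi–Sakurai-type benzylic substitution through the trialkoxybenzyl cation) gives the methallylated arene F3, and removal of the three methoxymethyl groups with ZnBr2 and propane-1-thiol returns to 27. C1' would then rest on substrate control by C3.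

**Step 7.** The unactivated iodide may react slowly, so proton transfer between enolate and product can set in. That would cause loss of the C10 configuration, regiochemical scrambling and over-alkylation. The fallback sets out from 12 and comes back at 14. N,N-Dimethylhydrazine in ethanol at 20 °C converts 12 into the dimethylhydrazone F4; deprotonation with LiN(iPr)2 and alkylation of the far more nucleophilic aza-enolate with 10 gives the alkylated hydrazone F5, and cleavage with CuCl2 in aqueous THF buffered at pH 7 returns to 14.

**Step 9.** Ring closure may be slow because both olefins are hindered (vinyl on a quaternary carbon, methylene flanked by two methines). Catalyst decay or intermolecular metathesis at the vinyl group could then take over. The fallback sets out from ketone 14 and comes back at 16: one equivalent of Mo(=CHCMe2Ph)(N-2,6-iPr2C6H3)[OCMe(CF3)2]2 in benzene exchanges its alkylidene with the vinyl group, and the new alkylidene olefinates the C1 ketone intramolecularly. Steps 8 and 9 are replaced and no new compound is formed on the way (F0).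

**Step 15.** The polyphenoxide salt may precipitate and the ylide may enolise the methyl ketone, leaving olefination incomplete. The fallback sets out from 25 and comes back at 27. TBSCl and imidazole in DMF trap the ring-opened form as the tris(silyl ether) ketone F6, Ph3P=CH2 (from Ph3PCH3Br and KOtBu) converts it into the tris(silyl ether) alkene F7, and Bu4NF returns to 27.

**Step 17.** The second formylation may stall on the deactivated monoaldehyde, or hydroxymethyl intermediates may condense to diarylmethanes. The fallback sets out from 28 and comes back at 30. TBSOTf and 2,6-lutidine give the tetrakis(silyl ether) F8, and K2CO3 in methanol frees the three phenols to leave the tertiary silyl ether F9. Vilsmeier–Haack diformylation (POCl3, DMF, MeCN, 0 → 20 °C, aqueous NaOAc) gives the dialdehyde F10, and HF·pyridine returns to 30.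

## Further compounds

F1 | step 14 | 2,4,6-tris(methoxymethoxy)phenyllithium | [Li]c1c(OCOC)cc(OCOC)cc1OCOC
F2 | step 14 | benzylic alcohol from F1 and 20 (C1' epimers) | COCOc1cc(OCOC)cc(OCOC)c1C(O)[C@]1(C)C=C2[C@H](C)CC[C@H](C(C)(C)O)[C@H]2CC1
F3 | step 14 | tris(methoxymethyl) ether of 27 | COCOc1cc(OCOC)cc(OCOC)c1[C@@H](CC(C)=C)[C@]1(C)C=C2[C@H](C)CC[C@H](C(C)(C)O)[C@H]2CC1
F4 | step 7 | N,N-dimethylhydrazone of 12 | CN(C)N=C1[C@H](C)CC[C@H](C(C)=C)C1
F5 | step 7 | N,N-dimethylhydrazone of 14 | CN(C)N=C1[C@H](C)CC[C@H](C(C)=C)[C@H]1CC[C@@](C)(C=C)CO[Si](C)(C)C(C)(C)C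
F0 | step 9 | none | none
F6 | step 15 | tris(tert-butyldimethylsilyl) ether of ketone 24 | CC(=O)C[C@H](c1c(O[Si](C)(C)C(C)(C)C)cc(O[Si](C)(C)C(C)(C)C)cc1O[Si](C)(C)C(C)(C)C)[C@]1(C)C=C2[C@H](C)CC[C@H](C(C)(C)O)[C@H]2CC1
F7 | step 15 | tris(tert-butyldimethylsilyl) ether of 27 | C=C(C)C[C@H](c1c(O[Si](C)(C)C(C)(C)C)cc(O[Si](C)(C)C(C)(C)C)cc1O[Si](C)(C)C(C)(C)C)[C@]1(C)C=C2[C@H](C)CC[C@H](C(C)(C)O)[C@H]2CC1
F8 | step 17 | tetrakis(tert-butyldimethylsilyl) ether of 28 | CC(C)C[C@H](c1c(O[Si](C)(C)C(C)(C)C)cc(O[Si](C)(C)C(C)(C)C)cc1O[Si](C)(C)C(C)(C)C)[C@]1(C)C=C2[C@H](C)CC[C@H](C(C)(C)O[Si](C)(C)C(C)(C)C)[C@H]2CC1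
F9 | step 17 | tertiary tert-butyldimethylsilyl ether of 28 | CC(C)C[C@H](c1c(O)cc(O)cc1O)[C@]1(C)C=C2[C@H](C)CC[C@H](C(C)(C)O[Si](C)(C)C(C)(C)C)[C@H]2CC1
F10 | step 17 | tertiary tert-butyldimethylsilyl ether of 30 | CC(C)C[C@H](c1c(O)c(C=O)c(O)c(C=O)c1O)[C@]1(C)C=C2[C@H](C)CC[C@H](C(C)(C)O[Si](C)(C)C(C)(C)C)[C@H]2CC1
A1 | alternative 1 | C2-keto decalin with C7 isopropenyl group and trimethoxyphenyl unit | CC(C)C[C@H](c1c(OC)cc(OC)cc1OC)[C@]1(C)C(=O)[C@@H]2[C@H](C)CC[C@H](C(C)=C)[C@H]2CC1
A2 | alternative 1 | ring A cyclohexenone carrying the C10–C11 side chain on C1 | CC(C)C[C@H](c1c(OC)cc(OC)cc1OC)[C@@]1(C)CCC=C([C@H](C)CCC=C(C)C)C1=O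
A3 | alternative 2 | alkylphloroglucinol dimethyl diester with triethylsilyl-protected carbinol | CC(C)C[C@H](c1c(O)c(C(=O)OC)c(O)c(C(=O)OC)c1O)[C@]1(C)C=C2[C@H](C)CC[C@H](C(C)(C)O[Si](CC)(CC)CC)[C@H]2CC1
A4 | alternative 2 | C1'-substituted malonyl dichloride | CC(C)C[C@H](C(C(=O)Cl)C(=O)Cl)[C@]1(C)C=C2[C@H](C)CC[C@H](C(C)(C)O[Si](CC)(CC)CC)[C@H]2CC1
A5 | alternative 2 | dimethyl 3-oxopentanedioate | COC(=O)CC(=O)CC(=O)OC
A6 | alternative 3 | C2-keto decalin with triethylsilyl-protected carbinol and trimethoxyphenyl unit | CC(C)C[C@H](c1c(OC)cc(OC)cc1OC)[C@]1(C)C(=O)[C@@H]2[C@H](C)CC[C@H](C(C)(C)O[Si](CC)(CC)CC)[C@H]2CC1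
A7 | alternative 3 | primary iodide with ring B acylcyclohexene | CC(C)C[C@H](c1c(OC)cc(OC)cc1OC)[C@@](C)(CCI)C(=O)C1=C[C@@H](C(C)(C)O[Si](CC)(CC)CC)CC[C@H]1C
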